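## Retrosynthetic overview

1. Ring atoms of the carbocycle: C1 (quaternary; CH3 and the vinyl group), C2H2, C3H2, C4(CH3)=C5H, C6H (bonded to C3 of coumarin B). The plan rests on the vicinal C1/C6 pair: in a cis-1,4-dimethylcyclohexa-2,5-diene C1 and C4 lie on a mirror plane and the alkenes C2=C3 and C6=C5 are enantiotopic. C2(=O)–C3 of coumarin B can be brought in as an acrylate ester hung from a CH2O arm on C1, the carbon that ends as the vinyl CH.
2. Last C=C: Horner–Wadsworth–Emmons union of the C1 carbaldehyde with the 3-ylmethyl phosphonate of coumarin A (its pyranone ring made on a side branch by Z-olefination and lactonisation), then desilylation.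
3. Pyranone ring of coumarin B: the unmasked ortho-phenol of a cis-fused α-benzylidene δ-lactone takes over the lactone carbonyl and releases C1–CH2OH; C2=C3 is saturated just before.
4. Key disconnection: the C6–C3(coumarin B) bond and the δ-lactone, by enantiotopic-alkene-selective 6-exo Heck cyclisation of the tethered (E)-α-bromocinnamate, with syn β-hydride loss from C4 giving C4=C5.
5. Ring order: carbocycle (Birch reductive methylation of 4-methylbenzoic acid) → δ-lactone → pyranone of coumarin B (the δ-lactone opens as it forms). The acyl part comes from 2,4-dihydroxy-3-methoxybenzaldehyde and a bromophosphonoacetate.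

Key step: step 9

Remark: the sense of induction of BINAP cannot be predicted with certainty for an ester tether; it is to be established on the first run of step 9.

Remark: the reductive methylation is expected to give both 1,4-diastereomers; the route assumes that the cis-dimethyl alcohol can be isolated in step 2, because only this isomer carries the C4 hydrogen on the face of the tether.

Abbreviations: TIPS = triisopropylsilyl; MOM = methoxymethyl; Ar = 3-methoxy-2-(methoxymethoxy)-4-[(triisopropylsilyl)oxy]phenyl.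

## Route

Step 1
Reactants: 1 4-methylbenzoic acid
Product: 3 1,4-dimethylcyclohexa-2,5-diene-1-carboxylic acid (cis/trans mixture), via Birch dianion 2 (not isolated)
Conditions: Li, NH3(l)/THF, −78 °C; then MeI, −78 °C → rt; aq. HCl
Reagents that add atoms: iodomethane, CI
Why: Birch reduction of the benzoate stops at the 1,4-dihydro stage as the C1 carbanion/carboxylate dianion (C4 is protonated by ammonia), and C-methylation at C1 (Birch reductive alkylation) creates the quaternary centre that blocks re-aromatisation; both 1,4-diastereomers are expected because the ring is nearly flat.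

Step 2
Reactants: 3 1,4-dimethylcyclohexa-2,5-diene-1-carboxylic acid (cis/trans mixture)
Product: 4 (cis-1,4-dimethylcyclohexa-2,5-dien-1-yl)methanol
Conditions: LiAlH4, THF, 0 °C → reflux; H2O work-up; chromatography on AgNO3–SiO2
Reagents that add atoms: none
Why: Hydride reduction of the acid leaves the skipped diene untouched, and the cis-dimethyl alcohol (CH2OH and the C4 hydrogen on the same face) is to be separated from the trans isomer on silver-nitrate-impregnated silica.

Step 3
Reactants: 5 2,4-dihydroxy-3-methoxybenzaldehyde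
Product: 6 2-hydroxy-3-methoxy-4-[(triisopropylsilyl)oxy]benzaldehyde
Conditions: i-Pr3SiCl (1.05 equiv), imidazole, DMF, 0 °C
Reagents that add atoms: chlorotriisopropylsilane, CC(C)[Si](Cl)(C(C)C)C(C)C
Why: Silylation should select the more acidic, unchelated 4-OH over the 2-OH that is hydrogen-bonded to the aldehyde, and the robust aryl silyl ether keeps the future 7-OH of coumarin B masked through the later oxidation and olefination.

Step 4
Reactants: 6 2-hydroxy-3-methoxy-4-[(triisopropylsilyl)oxy]benzaldehyde
Product: 7 3-methoxy-2-(methoxymethoxy)-4-[(triisopropylsilyl)oxy]benzaldehyde (ArCHO)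
Conditions: MOMCl, i-Pr2NEt, CH2Cl2, 0 °C → rt
Reagents that add atoms: chloromethyl methyl ether, COCCl
Why: O-alkylation of the remaining phenol gives a base-stable acetal that acid can later remove without loss of the silyl ether, so that only the oxygen destined to become O1 of coumarin B is set free.

Step 5
Reactants: 8 methyl 2-[bis(2,2,2-trifluoroethoxy)phosphoryl]acetate
Product: 9 methyl 2-[bis(2,2,2-trifluoroethoxy)phosphoryl]-2-bromoacetate
Conditions: NaH (2.0 equiv), THF, 0 °C; Br2 (1.0 equiv), −78 °C; AcOH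
Reagents that add atoms: bromine, BrBr
Why: Electrophilic bromination of the sodium phosphonoacetate anion, in which the second equivalent of base holds the more acidic monobromide as its anion and so limits dibromination.

Step 6
Reactants: 7 ArCHO; 9 methyl 2-[bis(2,2,2-trifluoroethoxy)phosphoryl]-2-bromoacetate
Product: 10 methyl (E)-2-bromo-3-Ar-prop-2-enoate (aryl cis to the ester)
Conditions: KN(SiMe3)2, 18-crown-6, THF, −78 °C
Reagents that add atoms: none
Why: Horner–Wadsworth–Emmons olefination in its Still–Gennari form: the electron-poor trifluoroethyl phosphonate eliminates under kinetic control and places the ester cis to the aryl group, which for the bromo reagent is the (E)-α-bromoacrylate that a diethyl bromophosphonoacetate would give only as a mixture of isomers.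

Step 7
Reactants: 10 methyl (E)-2-bromo-3-Ar-prop-2-enoate
Product: 11 (E)-2-bromo-3-Ar-prop-2-enoic acid
Conditions: Me3SnOH, ClCH2CH2Cl, 70 °C; 0.1 M HCl wash
Reagents that add atoms: trimethyltin hydroxide, C[Sn](C)(C)O
Why: Near-neutral ester cleavage by the tin hydroxide spares the aryl silyl ether (which aqueous hydroxide could remove), the acetal and the alkene geometry.

Step 8
Reactants: 11 (E)-2-bromo-3-Ar-prop-2-enoic acid; 4 (cis-1,4-dimethylcyclohexa-2,5-dien-1-yl)methanol
Product: 12 (cis-1,4-dimethylcyclohexa-2,5-dien-1-yl)methyl (E)-2-bromo-3-Ar-prop-2-enoate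
Conditions: DCC, DMAP (cat.), CH2Cl2, 0 °C → rt
Reagents that add atoms: none
Why: Steglich esterification through the acylpyridinium ion suits the neopentyl-type primary alcohol and is mild enough to keep the bromoalkene geometry and both phenol protecting groups.

Step 9
Reactants: 12 (cis-1,4-dimethylcyclohexa-2,5-dien-1-yl)methyl (E)-2-bromo-3-Ar-prop-2-enoate
Product: 13 (4Z,4aR,8aS)-4-(Ar-methylidene)-6,8a-dimethyl-4a,8a-dihydro-1H-isochromen-3(4H)-one (cis-fused; aryl cis to the lactone carbonyl; C4a = C6 and C8a = C1 of the carbocycle)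
Conditions: Pd2(dba)3 (5 mol %), BINAP (12 mol %, using the enantiomer that gives 13), Ag3PO4, CaCO3, NMP, 70 °C
Reagents that add atoms: none
Why: Oxidative addition of the electron-poor C–Br bond to zerovalent palladium–BINAP occurs with retention, silver removes bromide, and the cationic divalent vinylpalladium inserts one of the two enantiotopic ring alkenes syn, after which syn β-hydride elimination and base return the catalyst. The closest known reaction type is the enantioselective intramolecular Heck desymmetrisation of 1-substituted cyclohexa-2,5-dienes that carry a carbon-tethered vinyl halide or triflate and give cis-fused bicycles; here the tether is an ester that must reach its less favoured s-cis rotamer, which the quaternary C1 helps by pressing the chain ends together. The one ring that closes, the δ-lactone, forms 6-exo-trig (Cα to C6, palladium to C5). C4a and C8a arise together: their cis relation follows from the short tether, which reaches only the ring face that carries CH2O, and their absolute sense from the ligand's choice between C2=C3 and C6=C5. The step needs this alkene choice (ligand), a single direction of β-hydride loss (in the cis-dimethyl diene only the C4 hydrogen is syn to palladium and the C6 hydrogen is anti, so C4=C5 forms and C2=C3 stays) and retention of the bromoalkene geometry (so that the aryl group ends cis to the lactone carbonyl, as the coumarin closure requires).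

Step 10
Reactants: 13 (4Z,4aR,8aS)-4-(Ar-methylidene)-6,8a-dimethyl-4a,8a-dihydro-1H-isochromen-3(4H)-one
Product: 14 (4Z,4aR,8aS)-4-(Ar-methylidene)-6,8a-dimethyl-4a,7,8,8a-tetrahydro-1H-isochromen-3(4H)-one
Conditions: H2 (1 atm), RhCl(PPh3)3 (10 mol %), PhH/EtOH, rt
Reagents that add atoms: none
Why: Homogeneous hydrogenation with the neutral rhodium catalyst selects by steric access, so the cis-disubstituted C7=C8 bond (C2=C3 of the carbocycle) should be saturated by 1,2-addition while the trisubstituted C5=C6 and benzylidene bonds stay, as in the known selective reduction of the disubstituted bond of steroidal 1,4-dien-3-ones; no stereocentre is created, and the conjugated diene is removed before the acid of the next step.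

Step 11
Reactants: 14 (4Z,4aR,8aS)-4-(Ar-methylidene)-6,8a-dimethyl-4a,7,8,8a-tetrahydro-1H-isochromen-3(4H)-one
Product: 16 3-[(1R,6S)-6-(hydroxymethyl)-3,6-dimethylcyclohex-2-en-1-yl]-8-methoxy-7-[(triisopropylsilyl)oxy]-2H-chromen-2-one, via free phenol 15 (not isolated)
Conditions: p-TsOH·H2O (cat.), MeOH/THF, 45 °C
Reagents that add atoms: none
Why: Acid-catalysed acetal exchange with methanol frees the phenol, which sits cis to the lactone carbonyl across the benzylidene bond and should take over the acyl group (translactonisation, as in the known rearrangement of α-(2-hydroxybenzylidene) lactones to 3-(hydroxyalkyl)coumarins), driven by formation of the pyranone of coumarin B; the CH2OH on C1 is released and both stereocentres are untouched.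

Step 12
Reactants: 16 3-[(1R,6S)-6-(hydroxymethyl)-3,6-dimethylcyclohex-2-en-1-yl]-8-methoxy-7-[(triisopropylsilyl)oxy]-2H-chromen-2-one
Product: 17 (1S,2R)-2-{8-methoxy-2-oxo-7-[(triisopropylsilyl)oxy]-2H-chromen-3-yl}-1,4-dimethylcyclohex-3-ene-1-carbaldehyde
Conditions: Dess–Martin periodinane, CH2Cl2, 0 °C → rt
Reagents that add atoms: none
Why: Dess–Martin oxidation of the hindered primary alcohol gives an aldehyde without α-hydrogen, which cannot epimerise at C1, and the silyl-protected phenol is inert to the oxidant.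

Step 13
Reactants: 7 ArCHO
Product: 18 ethyl (Z)-3-Ar-2-methylprop-2-enoate (aryl cis to the ester)
Conditions: (CF3CH2O)2P(O)CH(CH3)CO2Et, KN(SiMe3)2, 18-crown-6, THF, −78 °C
Reagents that add atoms: ethyl 2-[bis(2,2,2-trifluoroethoxy)phosphoryl]propanoate, CCOC(=O)C(C)P(=O)(OCC(F)(F)F)OCC(F)(F)F
Why: Still–Gennari olefination should give the (Z)-α-methylcinnamate, in which the ester is cis to the aryl group as ring closure to coumarin A requires.

Step 14
Reactants: 18 ethyl (Z)-3-Ar-2-methylprop-2-enoate
Product: 20 8-methoxy-3-methyl-7-[(triisopropylsilyl)oxy]-2H-chromen-2-one, via phenol ester 19 (not isolated)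
Conditions: p-TsOH·H2O (cat.), MeOH, 45 °C
Reagents that add atoms: none
Why: Acid removes the acetal, and the phenol, held cis to the ester, lactonises with loss of ethanol to the pyranone ring of coumarin A.

Step 15
Reactants: 20 8-methoxy-3-methyl-7-[(triisopropylsilyl)oxy]-2H-chromen-2-one
Product: 21 3-(bromomethyl)-8-methoxy-7-[(triisopropylsilyl)oxy]-2H-chromen-2-one
Conditions: NBS, AIBN (cat.), PhCF3, 85 °C
Reagents that add atoms: N-bromosuccinimide, O=C1CCC(=O)N1Br
Why: Wohl–Ziegler bromination at the allylic 3-methyl group, whose radical is stabilised by the C3=C4 bond and the arene; radical conditions in a non-polar solvent are chosen to outrun electrophilic ring bromination.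

Step 16
Reactants: 21 3-(bromomethyl)-8-methoxy-7-[(triisopropylsilyl)oxy]-2H-chromen-2-one
Product: 22 diethyl ({8-methoxy-2-oxo-7-[(triisopropylsilyl)oxy]-2H-chromen-3-yl}methyl)phosphonate
Conditions: P(OEt)3 (neat), 130 °C
Reagents that add atoms: triethyl phosphite, CCOP(OCC)OCC
Why: Michaelis–Arbuzov reaction of the reactive allylic bromide, with bromoethane distilling off.

Step 17
Reactants: 22 diethyl ({8-methoxy-2-oxo-7-[(triisopropylsilyl)oxy]-2H-chromen-3-yl}methyl)phosphonate; 17 (1S,2R)-2-{8-methoxy-2-oxo-7-[(triisopropylsilyl)oxy]-2H-chromen-3-yl}-1,4-dimethylcyclohex-3-ene-1-carbaldehyde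
Product: 23 7,7'-bis-O-TIPS ether of the target, (E)-alkene, (1R,2R)
Conditions: NaN(SiMe3)2, THF, −78 °C → rt
Reagents that add atoms: none
Why: Horner–Wadsworth–Emmons olefination of the non-enolisable aldehyde with the semi-stabilised phosphonate anion should give the (E)-disubstituted alkene, favoured by the bulky quaternary neighbour, and leaves both stereocentres untouched.

Step 18
Reactants: 23 7,7'-bis-O-TIPS ether of the target
Product: 24 CNP0264408.1, 7-hydroxy-3-[(E)-2-[(1R,2R)-2-(7-hydroxy-8-methoxy-2-oxo-2H-chromen-3-yl)-1,4-dimethylcyclohex-3-en-1-yl]ethenyl]-8-methoxy-2H-chromen-2-one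
Conditions: Bu4NF, AcOH, THF, 0 °C
Reagents that add atoms: none
Why: Fluoride cleaves both aryl Si–O bonds, and acetic acid buffers the phenoxides so that neither lactone is opened.

## Compound list

1 | 4-methylbenzoic acid | Cc1ccc(C(=O)O)cc1 | starting material
2 | dilithium 1-carboxylato-4-methylcyclohexa-2,5-dien-1-ide (Birch dianion) | [Li+].[Li+].CC1C=C[C-](C(=O)[O-])C=C1 | intermediate
3 | 1,4-dimethylcyclohexa-2,5-diene-1-carboxylic acid (cis/trans mixture) | CC1C=CC(C)(C(=O)O)C=C1 | intermediate
4 | (cis-1,4-dimethylcyclohexa-2,5-dien-1-yl)methanol (methyl groups on one face, CH2OH and H-4 on the other) | C[C@H]1C=C[C@](C)(CO)C=C1 | intermediate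
5 | 2,4-dihydroxy-3-methoxybenzaldehyde | COc1c(O)ccc(C=O)c1O | starting material
6 | 2-hydroxy-3-methoxy-4-[(triisopropylsilyl)oxy]benzaldehyde | COc1c(O[Si](C(C)C)(C(C)C)C(C)C)ccc(C=O)c1O | intermediate
7 | 3-methoxy-2-(methoxymethoxy)-4-[(triisopropylsilyl)oxy]benzaldehyde | COc1c(O[Si](C(C)C)(C(C)C)C(C)C)ccc(C=O)c1OCOC | intermediate
8 | methyl 2-[bis(2,2,2-trifluoroethoxy)phosphoryl]acetate | COC(=O)CP(=O)(OCC(F)(F)F)OCC(F)(F)F | starting material
9 | methyl 2-[bis(2,2,2-trifluoroethoxy)phosphoryl]-2-bromoacetate | COC(=O)C(Br)P(=O)(OCC(F)(F)F)OCC(F)(F)F | intermediate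
10 | methyl (E)-2-bromo-3-{3-methoxy-2-(methoxymethoxy)-4-[(triisopropylsilyl)oxy]phenyl}prop-2-enoate | COC(=O)/C(Br)=C\c1ccc(O[Si](C(C)C)(C(C)C)C(C)C)c(OC)c1OCOC | intermediate
11 | (E)-2-bromo-3-{3-methoxy-2-(methoxymethoxy)-4-[(triisopropylsilyl)oxy]phenyl}prop-2-enoic acid | OC(=O)/C(Br)=C\c1ccc(O[Si](C(C)C)(C(C)C)C(C)C)c(OC)c1OCOC | intermediate
12 | (cis-1,4-dimethylcyclohexa-2,5-dien-1-yl)methyl (E)-2-bromo-3-{3-methoxy-2-(methoxymethoxy)-4-[(triisopropylsilyl)oxy]phenyl}prop-2-enoate | C[C@H]1C=C[C@](C)(COC(=O)/C(Br)=C\c2ccc(O[Si](C(C)C)(C(C)C)C(C)C)c(OC)c2OCOC)C=C1 | intermediate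
13 | (4Z,4aR,8aS)-4-{3-methoxy-2-(methoxymethoxy)-4-[(triisopropylsilyl)oxy]benzylidene}-6,8a-dimethyl-4a,8a-dihydro-1H-isochromen-3(4H)-one | O=C1OC[C@@]2(C)C=CC(C)=C[C@H]2/C1=C/c1ccc(O[Si](C(C)C)(C(C)C)C(C)C)c(OC)c1OCOC | intermediate
14 | (4Z,4aR,8aS)-4-{3-methoxy-2-(methoxymethoxy)-4-[(triisopropylsilyl)oxy]benzylidene}-6,8a-dimethyl-4a,7,8,8a-tetrahydro-1H-isochromen-3(4H)-one | O=C1OC[C@@]2(C)CCC(C)=C[C@H]2/C1=C/c1ccc(O[Si](C(C)C)(C(C)C)C(C)C)c(OC)c1OCOC | intermediate
15 | (4Z,4aR,8aS)-4-{2-hydroxy-3-methoxy-4-[(triisopropylsilyl)oxy]benzylidene}-6,8a-dimethyl-4a,7,8,8a-tetrahydro-1H-isochromen-3(4H)-one | O=C1OC[C@@]2(C)CCC(C)=C[C@H]2/C1=C/c1ccc(O[Si](C(C)C)(C(C)C)C(C)C)c(OC)c1O | intermediate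
16 | 3-[(1R,6S)-6-(hydroxymethyl)-3,6-dimethylcyclohex-2-en-1-yl]-8-methoxy-7-[(triisopropylsilyl)oxy]-2H-chromen-2-one | OC[C@@]1(C)CCC(C)=C[C@H]1c1cc2ccc(O[Si](C(C)C)(C(C)C)C(C)C)c(OC)c2oc1=O | intermediate
17 | (1S,2R)-2-{8-methoxy-2-oxo-7-[(triisopropylsilyl)oxy]-2H-chromen-3-yl}-1,4-dimethylcyclohex-3-ene-1-carbaldehyde | O=C[C@@]1(C)CCC(C)=C[C@H]1c1cc2ccc(O[Si](C(C)C)(C(C)C)C(C)C)c(OC)c2oc1=O | intermediate
18 | ethyl (Z)-3-{3-methoxy-2-(methoxymethoxy)-4-[(triisopropylsilyl)oxy]phenyl}-2-methylprop-2-enoate | CCOC(=O)/C(C)=C\c1ccc(O[Si](C(C)C)(C(C)C)C(C)C)c(OC)c1OCOC | intermediate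
19 | ethyl (Z)-3-{2-hydroxy-3-methoxy-4-[(triisopropylsilyl)oxy]phenyl}-2-methylprop-2-enoate | CCOC(=O)/C(C)=C\c1ccc(O[Si](C(C)C)(C(C)C)C(C)C)c(OC)c1O | intermediate
20 | 8-methoxy-3-methyl-7-[(triisopropylsilyl)oxy]-2H-chromen-2-one | Cc1cc2ccc(O[Si](C(C)C)(C(C)C)C(C)C)c(OC)c2oc1=O | intermediate
21 | 3-(bromomethyl)-8-methoxy-7-[(triisopropylsilyl)oxy]-2H-chromen-2-one | BrCc1cc2ccc(O[Si](C(C)C)(C(C)C)C(C)C)c(OC)c2oc1=O | intermediate
22 | diethyl ({8-methoxy-2-oxo-7-[(triisopropylsilyl)oxy]-2H-chromen-3-yl}methyl)phosphonate | CCOP(=O)(Cc1cc2ccc(O[Si](C(C)C)(C(C)C)C(C)C)c(OC)c2oc1=O)OCC | intermediate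
23 | 8-methoxy-3-[(E)-2-[(1R,2R)-2-{8-methoxy-2-oxo-7-[(triisopropylsilyl)oxy]-2H-chromen-3-yl}-1,4-dimethylcyclohex-3-en-1-yl]ethenyl]-7-[(triisopropylsilyl)oxy]-2H-chromen-2-one | COc1c(O[Si](C(C)C)(C(C)C)C(C)C)ccc2cc(/C=C/[C@@]3(C)CCC(C)=C[C@H]3c3cc4ccc(O[Si](C(C)C)(C(C)C)C(C)C)c(OC)c4oc3=O)c(=O)oc12 | intermediate
24 | CNP0264408.1, 7-hydroxy-3-[(E)-2-[(1R,2R)-2-(7-hydroxy-8-methoxy-2-oxo-2H-chromen-3-yl)-1,4-dimethylcyclohex-3-en-1-yl]ethenyl]-8-methoxy-2H-chromen-2-one | COc1c(O)ccc2cc(/C=C/[C@@]3(C)CCC(C)=C[C@H]3c3cc4ccc(O)c(OC)c4oc3=O)c(=O)oc12 | target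

## Step count and risks

Total steps: 18. Longest linear sequence: 11 steps (steps 3, 4, 6, 7, 8, 9, 10, 11, 12, 17 and 18, starting from 5).

Steps most likely to fail:

1. Step 9. The ligand may discriminate poorly between the two enantiotopic ring alkenes, all the more if the temperature needed to reach the s-cis ester rotamer loosens the chiral pocket, so that the lactone forms with low enantiomeric purity. The fallback sets out from 12 and comes back at 13. Ester 12 would be cyclised with an achiral catalyst (Pd(OAc)2, PPh3, Ag2CO3, MeCN, 80 °C), which should give the racemic cis-fused lactone F1. Its enantiomers would then be separated by preparative chromatography on a cellulose tris(3,5-dimethylphenylcarbamate) stationary phase, and the (4aR,8aS) enantiomer is 13; stereocontrol thus passes from the catalyst to a resolution.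

2. Step 10. Hydrogen may add 1,4 across the conjugated diene, the diene may isomerise or over-reduce, or uptake may stall because the diene binds rhodium too firmly. The fallback sets out from 13 and comes back at 16, with the order of the two steps reversed. Lactone 13 would first be treated with p-TsOH in MeOH/THF, which should free the phenol; the dienyl phenol lactone F2 (not isolated) should then rearrange to the dienyl coumarin alcohol F3. The homoallylic CH2OH of F3 would then direct a cationic iridium catalyst ([Ir(cod)(PCy3)(py)]PF6, H2, CH2Cl2, 0 °C) to the neighbouring disubstituted C=C, giving 16 by substrate-directed instead of sterically selected hydrogenation.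

3. Step 17. Addition of the semi-stabilised phosphonate anion to the neopentyl aldehyde may be slow, so that conjugate addition of the anion to C4 of a coumarin or its self-condensation takes over; the bromination of step 15 may also attack the electron-rich ring. The fallback sets out from 17 (and from 10 for the coupling partner), comes back at 23, and needs none of steps 13 to 16. Aldehyde 17 would be methylenated by a Wittig reaction (Ph3PCH3Br, KN(SiMe3)2, THF, −78 → 0 °C) to the vinyl compound F4. Bromo ester 10 with p-TsOH in MeOH should lose its acetal, and the phenol bromo ester F5 (not isolated) should lactonise to the 3-bromocoumarin F6. An intermolecular Heck reaction of F6 with F4 (Pd(OAc)2, P(o-tol)3, Ag2CO3, DMF, 80 °C) would then arylate the terminal vinyl carbon; β-hydride loss is possible only toward the (E)-alkene because the other neighbour is quaternary, and the product is 23.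

## Further compounds

F1 | step 9 | racemic cis-fused (4Z)-4-{3-methoxy-2-(methoxymethoxy)-4-[(triisopropylsilyl)oxy]benzylidene}-6,8a-dimethyl-4a,8a-dihydro-1H-isochromen-3(4H)-one (both enantiomers) | O=C1OC[C@@]2(C)C=CC(C)=C[C@H]2/C1=C/c1ccc(O[Si](C(C)C)(C(C)C)C(C)C)c(OC)c1OCOC.O=C1OC[C@]2(C)C=CC(C)=C[C@@H]2/C1=C/c1ccc(O[Si](C(C)C)(C(C)C)C(C)C)c(OC)c1OCOC
F2 | step 10 | (4Z,4aR,8aS)-4-{2-hydroxy-3-methoxy-4-[(triisopropylsilyl)oxy]benzylidene}-6,8a-dimethyl-4a,8a-dihydro-1H-isochromen-3(4H)-one | O=C1OC[C@@]2(C)C=CC(C)=C[C@H]2/C1=C/c1ccc(O[Si](C(C)C)(C(C)C)C(C)C)c(OC)c1O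
F3 | step 10 | 3-[(1R,6S)-6-(hydroxymethyl)-3,6-dimethylcyclohexa-2,4-dien-1-yl]-8-methoxy-7-[(triisopropylsilyl)oxy]-2H-chromen-2-one | OC[C@@]1(C)C=CC(C)=C[C@H]1c1cc2ccc(O[Si](C(C)C)(C(C)C)C(C)C)c(OC)c2oc1=O
F4 | step 17 | 3-[(1R,6R)-6-ethenyl-3,6-dimethylcyclohex-2-en-1-yl]-8-methoxy-7-[(triisopropylsilyl)oxy]-2H-chromen-2-one | C=C[C@@]1(C)CCC(C)=C[C@H]1c1cc2ccc(O[Si](C(C)C)(C(C)C)C(C)C)c(OC)c2oc1=O
F5 | step 17 | methyl (E)-2-bromo-3-{2-hydroxy-3-methoxy-4-[(triisopropylsilyl)oxy]phenyl}prop-2-enoate | COC(=O)/C(Br)=C\c1ccc(O[Si](C(C)C)(C(C)C)C(C)C)c(OC)c1O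
F6 | step 17 | 3-bromo-8-methoxy-7-[(triisopropylsilyl)oxy]-2H-chromen-2-one | Brc1cc2ccc(O[Si](C(C)C)(C(C)C)C(C)C)c(OC)c2oc1=O
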